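The readings were generated by integration with constants of no real substance, noise included.

If this flask has to be called within the hour, I count target per reagent charged and follow the substrate by the fraction left.

| flask | substrate | reagent in the second phase | remark | time | volume of the second phase over the first |
|---|---|---|---|---|---|
| cedar | 1 mM | 0.75 mM | run made earlier |  |  |
| birch | 1 mM | 1.1 mM | run made earlier |  |  |
| flask | 1.0 mM | 1.50 mM |  | 10 min | 0.25 |

| run | time / min | target / % | substrate / % |
|---|---|---|---|
| cedar | 0.667 | 18.2 | 81.9 |
| cedar | 2.00 | 21.0 | 74.5 |
| cedar | 4.00 | 24.5 | 65.7 |
| cedar | 6.00 | 25.4 | 60.2 |
| cedar | 8.00 | 25.8 | 54.1 |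
| birch | 1.50 | 29.1 | 66.8 |
| birch | 3.00 | 32.5 | 59.5 |
| birch | 5.00 | 34.6 | 49.8 |
| birch | 6.00 | 35.2 | 46.3 |
| birch | 8.00 | 36.9 | 40.5 |

(readings scatter by 0.5 percentage points)

* the target standing at 10 min, as a percentage of the substrate charged
* the change that raises the amount of target at 10 min, in percent of the substrate charged most ("none" if none brings more than 2 percentage points) (Sunday's / Saturday's / none)
* amount of target at 10 min, in percent of the substrate charged, after Saturday's

- in the second phase: reagent in the second phase; everything else is in the first
- charges count per volume of the first phase; a concentration in a rate is the amount of a species over the volume of its own phase; every rate counts per litre of the first phase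
- the earlier runs hold the two phases in the same ratio of volumes as the flask asked about

In the first instants substrate meets reagent fast. In the cedar run at 0.667 min the substrate lost, 18.1%, stands as target, 18.2%, one for one.

In the middle the picture changes. Between 2.00 min and 8.00 min the cedar fraction left falls from 74.5% to 54.1%, but target gains 4.8 percentage points, about a quarter of that loss, so the rest does not show as target.

By the end of the cedar run target lies nearly flat, and between the two runs its level follows the reagent. Read at 8.00 min, target over reagent charged is 0.344 in the cedar run and 0.335 in the birch run. I carry 0.340 as φ, the yield on reagent: target standing in mM per mM of reagent charged.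

For the flask, φ times 1.50 mM over 1.0 mM gives 51.0%, my own figure. Doubled reagent by the same rule asks 1.02 mM of target from 1.0 mM of substrate charged, so I do not trust the rule that far, but I expect Sunday's to gain more than 2 points. Cedar target at 0.667 min is already 70.5% of its reading at 8.00 min, so transfer does not look slow, and I expect little from Saturday's.

The forecast gives 47% (from 42% to 52%), lower than my figure. It names Sunday's as best and puts Saturday's at 50% (from 44% to 64%). Its ground: “The plateau scales with the reagent charge”.

The flask gives 49.8%. Sunday's is best, with 28 points gained against 0 points for Saturday's, which stands at 49.8%.

    reagent in the reaction phase ⇌ reagent in the second phase, rate k1*([reagent in the reaction phase] - [reagent in the second phase]/K1) per volume of the first phase (partition coefficient = 1.40, kL = 0.730 s⁻¹)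
    substrate + reagent in the reaction phase → target (k = 27.0 M⁻¹ s⁻¹)
    substrate + target → side product (k = 1.40 M⁻¹ s⁻¹)
    reagent in the reaction phase ⇌ dormant form (K = 17.0, k = 0.0710 s⁻¹)

The flask's own φ comes to 0.332, beside the 0.340 read from the earlier runs. Dormant form stands in the flask at 0.801 mM at 10.0 min, which is 0.534 of the reagent charged. On a neighbour flask charged with 1.7 mM of substrate, the rest as in this flask, φ, though read at 1 mM of substrate, gives the same target in mM as my figure for this flask, so 30.0% of its substrate. That neighbour flask gives 33.1%, with 0.556 mM of dormant form.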